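**Strategy.** The oxane (O1, C2 aryl, C3 side chain, C4 OH, C5, C6 arylethyl) is opened at O1–C2, which is made late by reductive etherification of an aryl ketone, and then at the two C–C bonds flanking the C4–C5 unit. The ring carries oxygen on C6 and on C4 with C5 between them, and C3 is alpha to the aryl-bearing C2: a double aldol pattern around one acetaldehyde unit. In one pot, an acetaldehyde enol silane adds to a 3-arylpropanal under a chiral confined acid (C5–C6), and the resulting β-silyloxy aldehyde is trapped by the boron enolate of an aryl ketone that already carries the side chain (C3–C4). The precursors are three open-chain pieces.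

Key step: step 10

Remarks on the chemistry:
- TBS = tert-butyldimethylsilyl, TES = triethylsilyl; all four phenols travel as TBS ethers.
- Side chain locants: C1'=C2' (styryl), C3' (on ring C3), C4' (carbinol).
- Assumption: in step 3 the antipode of the chiral ligand is the one that delivers the stated configuration.

Step 1
Reactants: 1 tert-butyl(4-iodophenoxy)dimethylsilane; 2 prop-2-en-1-ol
Product: 3 3-[4-(TBSO)phenyl]propanal
Conditions: Pd(OAc)2 (3 mol%), NaHCO3, Bu4NCl, DMF, 40 °C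
Reagents that add atoms: none
Why: Heck arylation of allyl alcohol (Jeffery conditions); the aryl group adds to the terminal carbon and β-hydride elimination toward the carbinol gives the enol, hence the aldehyde.

Step 2
Reactants: 1 tert-butyl(4-iodophenoxy)dimethylsilane; 4 but-3-en-1-ol
Product: 5 4-[4-(TBSO)phenyl]butanal
Conditions: Pd(OAc)2 (3 mol%), LiOAc, LiCl, Bu4NCl, DMF, 60 °C
Reagents that add atoms: none
Why: Heck arylation with chain walking; repeated Pd–H elimination and re-addition should move the double bond to the carbinol carbon and release the aldehyde.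

Step 3
Reactants: 5 4-[4-(TBSO)phenyl]butanal; 6 methyl propiolate
Product: 7 methyl (4S)-4-hydroxy-7-[4-(TBSO)phenyl]hept-2-ynoate
Conditions: (R,R)-2,6-bis{[2-(hydroxydiphenylmethyl)pyrrolidin-1-yl]methyl}-4-methylphenol (10 mol%), Me2Zn, Ph3PO (20 mol%), toluene, 4 °C; aq. NH4Cl
Reagents that add atoms: none
Why: Zinc–ProPhenol catalysed asymmetric alkynylation of an aldehyde; the dinuclear zinc complex should deliver the alkynyl group to one aldehyde face and set C4' (S).

Step 4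
Reactants: 7 methyl (4S)-4-hydroxy-7-[4-(TBSO)phenyl]hept-2-ynoate
Product: 9 (5S)-5-{3-[4-(TBSO)phenyl]propyl}furan-2(5H)-one, via (Z)-hydroxy enoate 8 (not isolated)
Conditions: H2 (1 atm), Pd/CaCO3 poisoned with Pb(OAc)2, quinoline, EtOAc, 23 °C; then pyridinium p-toluenesulfonate (cat.), toluene, 50 °C
Reagents that add atoms: none
Why: Lindlar semi-hydrogenation gives the (Z)-enoate, whose hydroxyl and ester are cis and should lactonise; the stereocentre is untouched.

Step 5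
Reactants: 9 (5S)-5-{3-[4-(TBSO)phenyl]propyl}furan-2(5H)-one; 10 vinylmagnesium bromide
Product: 11 (4S,5S)-4-ethenyl-5-{3-[4-(TBSO)phenyl]propyl}oxolan-2-one
Conditions: CuI (20 mol%), THF, −78 → −40 °C; aq. NH4Cl
Reagents that add atoms: none
Why: Copper-catalysed conjugate addition to a butenolide; the vinyl group should enter anti to the C5 substituent and set C3' in the trans relation.

Step 6
Reactants: 11 (4S,5S)-4-ethenyl-5-{3-[4-(TBSO)phenyl]propyl}oxolan-2-one; 1 tert-butyl(4-iodophenoxy)dimethylsilane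
Product: 12 (4S,5S)-4-{(E)-2-[4-(TBSO)phenyl]ethenyl}-5-{3-[4-(TBSO)phenyl]propyl}oxolan-2-one
Conditions: Pd(OAc)2 (5 mol%), P(o-tolyl)3 (10 mol%), Et3N, MeCN, 80 °C
Reagents that add atoms: none
Why: Heck arylation of the terminal vinyl group; syn insertion and syn β-hydride elimination toward the benzylic position should give the conjugated (E)-styrene.

Step 7
Reactants: 1 tert-butyl(4-iodophenoxy)dimethylsilane; 12 (4S,5S)-4-{(E)-2-[4-(TBSO)phenyl]ethenyl}-5-{3-[4-(TBSO)phenyl]propyl}oxolan-2-one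
Product: 14 (3S,4S)-4-hydroxy-1,7-bis[4-(TBSO)phenyl]-3-{(E)-2-[4-(TBSO)phenyl]ethenyl}heptan-1-one, via aryllithium 13 (not isolated)
Conditions: 1, n-BuLi, THF, −78 °C; then 12, −78 °C; aq. NH4Cl
Reagents that add atoms: none
Why: Iodine–lithium exchange, then addition of the aryllithium to the lactone carbonyl; the lithium lactolate is stable at −78 °C, so a single addition should give the aryl ketone (C2) and free O4'.

Step 8
Reactants: 14 (3S,4S)-4-hydroxy-1,7-bis[4-(TBSO)phenyl]-3-{(E)-2-[4-(TBSO)phenyl]ethenyl}heptan-1-one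
Product: 15 (3S,4S)-4-(TBSO)-1,7-bis[4-(TBSO)phenyl]-3-{(E)-2-[4-(TBSO)phenyl]ethenyl}heptan-1-one
Conditions: TBSCl, imidazole, 4-(dimethylamino)pyridine (cat.), DMF, 40 °C
Reagents that add atoms: tert-butyldimethylsilyl chloride CC(C)(C)[Si](C)(C)Cl
Why: Silylation of the open-chain secondary alcohol (the aryl ketone form should dominate over the lactol); this keeps O4' out of step 11 and is more acid-stable than the TES ether removed there.

Step 9
Reactants: 16 tetrahydrofuran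
Product: 18 triethyl(ethenyloxy)silane, via lithium ethenolate 17 (not isolated)
Conditions: n-BuLi, THF, 25 °C, 16 h; then Et3SiCl, 0 °C
Reagents that add atoms: chlorotriethylsilane CC[Si](CC)(CC)Cl
Why: α-Lithiation of tetrahydrofuran and cycloreversion gives ethene and the lithium enolate of acetaldehyde, which is O-silylated.

Step 10
Reactants: 3 3-[4-(TBSO)phenyl]propanal; 18 triethyl(ethenyloxy)silane; 15 (3S,4S)-4-(TBSO)-1,7-bis[4-(TBSO)phenyl]-3-{(E)-2-[4-(TBSO)phenyl]ethenyl}heptan-1-one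
Product: 21 (2S,3S,5S)-3-hydroxy-5-(triethylsilyloxy)-1,7-bis[4-(TBSO)phenyl]-2-{(1E,3R,4S)-4-(TBSO)-1,7-bis[4-(TBSO)phenyl]hept-1-en-3-yl}heptan-1-one, via silyloxy aldehyde 19 (not isolated), via boron enolate 20 (not isolated)
Conditions: 3, 18, IDPi acid HN[P(=NSO2CF3)(O2C20H10Ar2)]2 from 3,3'-diaryl-BINOL (1 mol%, the IDPi enantiomer that delivers the S aldehyde 19), CH2Cl2, −40 °C; then added to 20 [from 15, (c-C6H11)2BCl, Et3N, Et2O, −78 → 0 °C] at −78 °C, → −20 °C; MeOH, pH 7 buffer, H2O2, 0 °C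
Reagents that add atoms: none
Why: The IDPi acid is silylated by 18 and the resulting silylium–imidodiphosphorimidate ion pair activates 3; the enol silane carbon (C5) adds to the aldehyde carbon (C6) inside the confined chiral anion with the silyl group ending on the new oxygen, and aldehyde 19 is then captured by the (E)-enol borinate 20 through a closed Zimmerman–Traxler chair that joins C3 to C4. The closest known reaction types are the confined-acid-catalysed single Mukaiyama aldolization of acetaldehyde enol silanes and the anti-selective aldol addition of (E)-dicyclohexylboron enolates of aryl ketones. No ring is closed here; the oxane is closed in step 11. C6 (S) is set by the chiral counter-anion, C4 follows from the (E)-enolate geometry in the chair (3,4-anti), and C3 is set by allylic 1,3-strain in 20, which holds the C3'–H bond in the enolate plane so that the aldehyde adds anti to the bulky C4' branch. The step needs mono-addition of the acetaldehyde unit and reaction at the aldehyde only: the confined catalyst should reject the larger β-silyloxy aldehyde as a second acceptor, 15 has a single enolizable position, and the silyloxy centre of 19 exerts little 1,3-induction in a closed boron transition state, so the enolate face decides.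

Step 11
Reactants: 21 (2S,3S,5S)-3-hydroxy-5-(triethylsilyloxy)-1,7-bis[4-(TBSO)phenyl]-2-{(1E,3R,4S)-4-(TBSO)-1,7-bis[4-(TBSO)phenyl]hept-1-en-3-yl}heptan-1-one
Product: 23 (2S,3S,4S,6S)-2-[4-(TBSO)phenyl]-6-{2-[4-(TBSO)phenyl]ethyl}-3-{(1E,3R,4S)-4-(TBSO)-1,7-bis[4-(TBSO)phenyl]hept-1-en-3-yl}oxan-4-ol, via dihydroxy ketone 22 (not isolated)
Conditions: pyridinium p-toluenesulfonate (cat.), MeOH/CH2Cl2, 0 °C; then Et3SiH, BF3·OEt2, CH2Cl2/MeCN, −40 °C
Reagents that add atoms: none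
Why: Reductive etherification: selective TES removal frees O at C6, the six-membered hemiketal ionises to an aryl-stabilised cyclic oxocarbenium ion, and axial hydride delivery on the half-chair with the C6 chain pseudo-equatorial should set C2 in the 2,6-cis relation.

Step 12
Reactants: 23 (2S,3S,4S,6S)-2-[4-(TBSO)phenyl]-6-{2-[4-(TBSO)phenyl]ethyl}-3-{(1E,3R,4S)-4-(TBSO)-1,7-bis[4-(TBSO)phenyl]hept-1-en-3-yl}oxan-4-ol
Product: 24 CNP0132332.1, (2S,3S,4S,6S)-3-[(1E,3R,4S)-4-hydroxy-1,7-bis(4-hydroxyphenyl)hept-1-en-3-yl]-2-(4-hydroxyphenyl)-6-[2-(4-hydroxyphenyl)ethyl]oxan-4-ol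
Conditions: Bu4NF, AcOH, THF, 0 → 23 °C
Reagents that add atoms: none
Why: Fluoride cleavage of the four aryl silyl ethers and the secondary silyl ether; acetic acid buffers the phenoxides so that the benzylic C2–O1 bond should not open.

**Compound list**

1 | tert-butyl(4-iodophenoxy)dimethylsilane | CC(C)(C)[Si](C)(C)Oc1ccc(I)cc1 | starting material
2 | prop-2-en-1-ol | OCC=C | starting material
3 | 3-[4-(TBSO)phenyl]propanal | O=CCCc1ccc(O[Si](C)(C)C(C)(C)C)cc1 | intermediate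
4 | but-3-en-1-ol | OCCC=C | starting material
5 | 4-[4-(TBSO)phenyl]butanal | O=CCCCc1ccc(O[Si](C)(C)C(C)(C)C)cc1 | intermediate
6 | methyl propiolate | COC(=O)C#C | starting material
7 | methyl (4S)-4-hydroxy-7-[4-(TBSO)phenyl]hept-2-ynoate | COC(=O)C#C[C@@H](O)CCCc1ccc(O[Si](C)(C)C(C)(C)C)cc1 | intermediate
8 | methyl (2Z,4S)-4-hydroxy-7-[4-(TBSO)phenyl]hept-2-enoate | COC(=O)/C=C\[C@@H](O)CCCc1ccc(O[Si](C)(C)C(C)(C)C)cc1 | intermediate (not isolated)
9 | (5S)-5-{3-[4-(TBSO)phenyl]propyl}furan-2(5H)-one | O=C1C=C[C@H](CCCc2ccc(O[Si](C)(C)C(C)(C)C)cc2)O1 | intermediate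
10 | vinylmagnesium bromide | C=C[Mg]Br | starting material
11 | (4S,5S)-4-ethenyl-5-{3-[4-(TBSO)phenyl]propyl}oxolan-2-one (trans) | C=C[C@@H]1CC(=O)O[C@H]1CCCc1ccc(O[Si](C)(C)C(C)(C)C)cc1 | intermediate
12 | (4S,5S)-4-{(E)-2-[4-(TBSO)phenyl]ethenyl}-5-{3-[4-(TBSO)phenyl]propyl}oxolan-2-one | CC(C)(C)[Si](C)(C)Oc1ccc(/C=C/[C@@H]2CC(=O)O[C@H]2CCCc2ccc(O[Si](C)(C)C(C)(C)C)cc2)cc1 | intermediate
13 | 4-(TBSO)phenyllithium | [Li]c1ccc(O[Si](C)(C)C(C)(C)C)cc1 | intermediate (not isolated)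
14 | (3S,4S)-4-hydroxy-1,7-bis[4-(TBSO)phenyl]-3-{(E)-2-[4-(TBSO)phenyl]ethenyl}heptan-1-one | CC(C)(C)[Si](C)(C)Oc1ccc(/C=C/[C@H](CC(=O)c2ccc(O[Si](C)(C)C(C)(C)C)cc2)[C@@H](O)CCCc2ccc(O[Si](C)(C)C(C)(C)C)cc2)cc1 | intermediate
15 | (3S,4S)-4-(TBSO)-1,7-bis[4-(TBSO)phenyl]-3-{(E)-2-[4-(TBSO)phenyl]ethenyl}heptan-1-one | CC(C)(C)[Si](C)(C)Oc1ccc(/C=C/[C@H](CC(=O)c2ccc(O[Si](C)(C)C(C)(C)C)cc2)[C@@H](O[Si](C)(C)C(C)(C)C)CCCc2ccc(O[Si](C)(C)C(C)(C)C)cc2)cc1 | intermediate
16 | tetrahydrofuran | C1CCOC1 | starting material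
17 | lithium ethenolate | [Li]OC=C | intermediate (not isolated)
18 | triethyl(ethenyloxy)silane | CC[Si](CC)(CC)OC=C | intermediate
19 | (3S)-5-[4-(TBSO)phenyl]-3-(triethylsilyloxy)pentanal | O=CC[C@@H](O[Si](CC)(CC)CC)CCc1ccc(O[Si](C)(C)C(C)(C)C)cc1 | intermediate (not isolated)
20 | (E)-enol dicyclohexylborinate of 15 | CC(C)(C)[Si](C)(C)Oc1ccc(/C=C/[C@H](/C=C(/OB(C2CCCCC2)C2CCCCC2)c2ccc(O[Si](C)(C)C(C)(C)C)cc2)[C@@H](O[Si](C)(C)C(C)(C)C)CCCc2ccc(O[Si](C)(C)C(C)(C)C)cc2)cc1 | intermediate (not isolated)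
21 | (2S,3S,5S)-3-hydroxy-5-(triethylsilyloxy)-1,7-bis[4-(TBSO)phenyl]-2-{(1E,3R,4S)-4-(TBSO)-1,7-bis[4-(TBSO)phenyl]hept-1-en-3-yl}heptan-1-one | CC(C)(C)[Si](C)(C)Oc1ccc(/C=C/[C@H]([C@H](C(=O)c2ccc(O[Si](C)(C)C(C)(C)C)cc2)[C@@H](O)C[C@@H](O[Si](CC)(CC)CC)CCc2ccc(O[Si](C)(C)C(C)(C)C)cc2)[C@@H](O[Si](C)(C)C(C)(C)C)CCCc2ccc(O[Si](C)(C)C(C)(C)C)cc2)cc1 | intermediate
22 | (2S,3S,5S)-3,5-dihydroxy-1,7-bis[4-(TBSO)phenyl]-2-{(1E,3R,4S)-4-(TBSO)-1,7-bis[4-(TBSO)phenyl]hept-1-en-3-yl}heptan-1-one (in equilibrium with its six-membered hemiketal) | CC(C)(C)[Si](C)(C)Oc1ccc(/C=C/[C@H]([C@H](C(=O)c2ccc(O[Si](C)(C)C(C)(C)C)cc2)[C@@H](O)C[C@@H](O)CCc2ccc(O[Si](C)(C)C(C)(C)C)cc2)[C@@H](O[Si](C)(C)C(C)(C)C)CCCc2ccc(O[Si](C)(C)C(C)(C)C)cc2)cc1 | intermediate (not isolated)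
23 | (2S,3S,4S,6S)-2-[4-(TBSO)phenyl]-6-{2-[4-(TBSO)phenyl]ethyl}-3-{(1E,3R,4S)-4-(TBSO)-1,7-bis[4-(TBSO)phenyl]hept-1-en-3-yl}oxan-4-ol | CC(C)(C)[Si](C)(C)Oc1ccc(/C=C/[C@H]([C@@H]2[C@@H](c3ccc(O[Si](C)(C)C(C)(C)C)cc3)O[C@@H](CCc3ccc(O[Si](C)(C)C(C)(C)C)cc3)C[C@@H]2O)[C@@H](O[Si](C)(C)C(C)(C)C)CCCc2ccc(O[Si](C)(C)C(C)(C)C)cc2)cc1 | intermediate
24 | CNP0132332.1, (2S,3S,4S,6S)-3-[(1E,3R,4S)-4-hydroxy-1,7-bis(4-hydroxyphenyl)hept-1-en-3-yl]-2-(4-hydroxyphenyl)-6-[2-(4-hydroxyphenyl)ethyl]oxan-4-ol | Oc1ccc(/C=C/[C@H]([C@@H]2[C@@H](c3ccc(O)cc3)O[C@@H](CCc3ccc(O)cc3)C[C@@H]2O)[C@@H](O)CCCc2ccc(O)cc2)cc1 | target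

**Totals**

Total step count: 12. Longest linear sequence: 10 steps (1 → 5 → 7 → 9 → 11 → 12 → 14 → 15 → 21 → 23 → 24).

**Steps most likely to fail**

Step 10. The risk is poor facial selectivity in the boron aldol: the enolate-face bias from C3' may be modest or opposed by the silyloxy centre of 19, which would leave C3/C4 epimers. The fallback replaces aldol control by thermodynamic and reagent control. It sets out from crude 23 as obtained after step 11 together with its C3/C4 epimers. Dess–Martin oxidation gives the oxan-4-one F1. 1,8-Diazabicyclo[5.4.0]undec-7-ene in CH2Cl2 then equilibrates C3 (enolization) and C2 (retro-oxa-Michael and oxa-Michael) to the all-equatorial 2,3-trans-2,6-cis ketone. LiBH(s-Bu)3 in THF at −78 °C should attack from the equatorial side and give the axial C4 alcohol, which is 23.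

Step 11. The risks are dehydration of the β-hydroxy ketone, capture of the cation by O4' in a five-membered ring, and over-reduction of the electron-rich benzylic C–O bond. The fallback is an SN1 etherification at the alcohol oxidation level. It sets out from 21: NaBH4 in MeOH reduces the aryl ketone to the benzylic alcohol F2 (either C2 epimer). Pyridinium p-toluenesulfonate in MeOH removes the TES group, and p-toluenesulfonic acid (cat.) in CH2Cl2 ionises the para-silyloxybenzylic alcohol. The cation is trapped by the oxygen on C6 under thermodynamic control (2,6-cis, aryl equatorial), which returns the route to 23.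

Step 3. The risks are erosion of enantioselectivity and self-aldol of the linear aldehyde under Me2Zn. The fallback replaces the asymmetric addition by an asymmetric reduction. It sets out from 5: addition of lithiated methyl propiolate (LiN(SiMe3)2, THF, −78 °C) gives the racemic alcohol F3, and MnO2 oxidises it to the ynone F4. Transfer hydrogenation with RuCl(p-cymene)[(S,S)-TsDPEN] and HCO2H/Et3N should then give the (4S)-alcohol, which is 7.

**Further compounds**

F1 | step 10 | (2S,3R,6S)-2-[4-(TBSO)phenyl]-6-{2-[4-(TBSO)phenyl]ethyl}-3-{(1E,3R,4S)-4-(TBSO)-1,7-bis[4-(TBSO)phenyl]hept-1-en-3-yl}oxan-4-one | CC(C)(C)[Si](C)(C)Oc1ccc(/C=C/[C@H]([C@@H]2[C@@H](c3ccc(O[Si](C)(C)C(C)(C)C)cc3)O[C@@H](CCc3ccc(O[Si](C)(C)C(C)(C)C)cc3)CC2=O)[C@@H](O[Si](C)(C)C(C)(C)C)CCCc2ccc(O[Si](C)(C)C(C)(C)C)cc2)cc1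
F2 | step 11 | (2S,3S,5S)-5-(triethylsilyloxy)-1,7-bis[4-(TBSO)phenyl]-2-{(1E,3R,4S)-4-(TBSO)-1,7-bis[4-(TBSO)phenyl]hept-1-en-3-yl}heptane-1,3-diol (C1 epimers) | CC(C)(C)[Si](C)(C)Oc1ccc(/C=C/[C@H]([C@H](C(O)c2ccc(O[Si](C)(C)C(C)(C)C)cc2)[C@@H](O)C[C@@H](O[Si](CC)(CC)CC)CCc2ccc(O[Si](C)(C)C(C)(C)C)cc2)[C@@H](O[Si](C)(C)C(C)(C)C)CCCc2ccc(O[Si](C)(C)C(C)(C)C)cc2)cc1
F3 | step 3 | methyl 4-hydroxy-7-[4-(TBSO)phenyl]hept-2-ynoate (racemic) | COC(=O)C#CC(O)CCCc1ccc(O[Si](C)(C)C(C)(C)C)cc1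
F4 | step 3 | methyl 4-oxo-7-[4-(TBSO)phenyl]hept-2-ynoate | COC(=O)C#CC(=O)CCCc1ccc(O[Si](C)(C)C(C)(C)C)cc1
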